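The data stem from a simulated flask from invented constants, and the scatter is random.

Conversion of 50.0% of the two substrates together is what each equivalent of partner pays for, since each product consumes one partner and equivalents refer to the left-handed substrate.

common to all: left-handed substrate 0.30 M; right-handed substrate 0.30 M; precatalyst 4.5 mol%
- autumn: partner 1.6 equiv; protic impurity 0.015 M; run made earlier
- noon: partner 2.1 equiv; protic impurity 0.015 M; run made earlier
- delta: partner 1.20 equiv; protic impurity 0.0150 M; time 30 h
- epsilon: partner 1.80 equiv; protic impurity 0.0150 M; time 30 h

- autumn (time / h: left-handed product / %, right-handed product / %): 3.00: 60.3, 6.8; 6.00: 67.3, 6.9; 10.0: 69.3, 7.2; 12.0: 69.3, 7.8; 15.0: 68.8, 7.1; 20.0: 69.7, 7.7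
- noon (time / h: left-handed product / %, right-handed product / %): 1.00: 50.4, 3.8; 3.00: 65.5, 10.5; 6.00: 74.0, 15.0; 10.0: 79.0, 16.4; 12.0: 80.3, 16.2; 15.0: 80.4, 16.0; 20.0: 83.2, 16.1

(scatter of a reading: 0.5 percentage points)

- catalyst is single-handed; left-handed substrate and right-handed substrate are mirror images of each other, charged as a racemate, each of them at the stated concentration
- the analysis behind the earlier runs scatters by 0.5 percentage points, standard deviation
- steps thought possible: partner + catalyst + left-handed substrate -> catalyst + left-handed product; partner + catalyst + right-handed substrate -> catalyst + right-handed product; left-handed substrate <-> right-handed substrate; partner + precatalyst -> catalyst + spent reagent; partner + protic impurity -> quenched reagent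
- an excess is the difference of the two amounts in percent of their sum
- an excess is below zero if the other one leads

- which of the two ends with the higher excess of left-handed product over right-handed product in the product ("neither" if they lie within 2 percentage points) (delta / epsilon / neither)
- excess of left-handed product over right-handed product in the product at the end, delta
- excess of left-handed product over right-handed product in the product at the end, epsilon

The partner charge has to be known well: from autumn to noon, 0.500 equiv more partner took the excess at the last reading from 80.1% to 67.6%. The protic impurity costs 2.50% of conversion, and the precatalyst, if fully activated, 2.25%, so each charge takes less conversion than one equivalent of partner pays for. Time matters little once the autumn totals flatten: 76.5% at 10.0 h and 77.4% at 20.0 h.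

For delta, partner charged less protic impurity comes to 57.5% of the two substrates charged. This is the partner budget, the conversion that partner, here the limiting reagent, can pay for before activation of precatalyst takes its share. The autumn budget, 77.5%, stands close to the autumn total at the last reading. The noon budget, 102.5%, exceeds the charge, and its total reads 99.3%. The epsilon budget is 87.5%. Delta's budget lies near the first noon reading, total 54.2%, whose excess, 86.0%, serves here as the estimate for delta. Interpolating on total between the last autumn and noon readings gives epsilon 74.3%. This reckoning therefore puts delta higher.

The forecast, reasoning that “Right-handed product forms while partner is plentiful”, gave delta 87% and epsilon 75%, with delta higher.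

The flasks give 87.5% for delta and 76.6% for epsilon.

    partner + catalyst + left-handed substrate → catalyst + left-handed product (k = 2300 L² mol⁻² h⁻¹)
    partner + catalyst + right-handed substrate → catalyst + right-handed product (k = 81.0 L² mol⁻² h⁻¹)
    left-handed substrate ⇌ right-handed substrate (k = 0.210 h⁻¹)
    partner + precatalyst → catalyst + spent reagent (k = 1.10 L mol⁻¹ h⁻¹)
    partner + protic impurity → quenched reagent (k = 35.0 L mol⁻¹ h⁻¹)

Delta stands above epsilon because of the difference in partner: epsilon given delta's partner returns 87.5% instead of 76.6%. Delta's conversion is 56.7% against a budget of 57.5%, and its spent reagent, 0.00480 M, equals 0.799% of the two substrates charged, the size of that gap.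

With 0.480 equiv of partner, otherwise as delta, the budget is 21.5%. That flask holds 21.1% of product at 30.0 h, with excess 92.1%.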